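The readings come from a simulation for an exercise, noise included.

Decide first to compare the amber and ochre flasks at equal conversion, not at equal time, as the question does.

| setting | amber | ochre | flask |
|---|---|---|---|
| X | 1 M | 1 M | 1.0 M |
| Z | 1 M | 1 M | 1.0 M |
| E | 1.2 equiv | 1.2 equiv | 1.20 equiv |
| L | 3.8 mol% | 5.7 mol% | 3.8 mol% |
| remark | the very flask that is asked about, followed so far | run made earlier |  |

| run | time / h | D / % | X / % |
|---|---|---|---|
| amber | 0.333 | 8 | 49 |
| amber | 1.00 | 13 | 39 |
| amber | 1.50 | 15 | 30 |
| amber | 2.50 | 27 | 29 |
| amber | 4.00 | 26 | 24 |
| amber | 5.00 | 28 | 21 |
| amber | 6.00 | 29 | 17 |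
| ochre | 0.833 | 16 | 34 |
| ochre | 1.33 | 24 | 32 |
| ochre | 2.00 | 25 | 28 |
| ochre | 3.00 | 31 | 20 |
| ochre | 5.00 | 32 | 14 |
| ochre | 6.00 | 36 | 16 |
| ochre | 10.0 | 38 | 12 |

(each reading ± 2 percentage points)

- L is single-handed; X and Z are mirror images of each other, charged as a racemate, each of them at the stated concentration

* apparent order in L when 20% of the X and Z together are converted (percent change of the rate of making D for one percent more L charged)

Two chemists disagree. The first holds that everything here runs with L, so time counts only as L·t and the rate at fixed conversion grows in step with L. The forecast speaks for this view: “the curves roughly collapse on L·t”, and it gives 1.05.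

The second holds that E also leaks away by the clock, whatever the L. In ochre at 10.0 h, the readings are D 38% and X 12%, so by these readings 0.440 M of E has made no D.

She takes the rate of making D as proportional to L, E and X, and the leak as proportional to E. E then cancels from their ratio, so ln(starting X / X) equals a times the leak w, with a proportional to L. Ochre's readings give a = 3.24 /M, so she takes 2.16 /M for amber.

At 20% conversion, counted all as X, amber's X is 0.600 M, so w = 0.236 M and E = 0.564 M. More L shrinks w in proportion, so the order is one plus the clock share s, the leak over the E present: s = 0.419. Any E unspent or spent on Z was counted as leak, so she calls 1.42 a high estimate and expects an order between one and that.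

    E + L → G (k = 4.70 × 10⁻⁴ /M/min)
    E → Q (k = 0.00120 /min)
    E + L + X → L + D (k = 0.130 /M²/min)
    E + L + Z → L + J (k = 0.0110 /M²/min)

Amber gives 1.2, higher than the forecast and lower than her high estimate. In amber at 1.50 h, Q stands at 0.101 M beside E at 0.730 M. By her rule the first view comes right where s is small beside one, which is toward the start of amber. By her rule, twice the E leaves w unchanged at that conversion, so the rate factor is one plus the E charged, times one plus s, over the E charged less that converted. This runs from 2.50 with s zero to 3.13 with her s, and the run with twice the E gives 2.75.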